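**Retrosynthetic overview**
1. Target 21 is a (2S)-flavanone. The three MOM ethers come off last, after one double cross-metathesis has turned the allyl groups at C8 and C2' into the two prenyl groups.
2. Ring C is opened at O1–C8a and at C4–C4a. Ring A becomes aryne 18 (triple bond C4a≡C8a, from ortho-silylaryl triflate 8). The chain O1–C2–C3–C4 becomes the (S)-beta-silyloxy ester 16, which already carries ring B and the stereocentre.
3. Enabling feature: O1 and the C4 carbonyl carbon sit on neighbouring ring A carbons C8a and C4a. C4a lies next to the C5 oxygen, which polarises the aryne so that oxygen adds at C8a and the carbanion appears at C4a. Only C2 and C3 separate O1 from C4, so the carbanion meets the ester in a six-membered closure.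
4. C2 is set by asymmetric transfer hydrogenation of beta-keto ester 14. Both allyl groups come from aromatic Claisen rearrangements, on ring A from phloroglucinol 1 and on ring B from 3,4-dihydroxybenzaldehyde 9.
5. Rings A and B are bought as benzene rings. Ring C is the only ring formed, in step 13.

Key step: step 13

Remark: flavanone numbering is used throughout (O1, C2, C3, C4, C4a, C5 to C8, C8a for rings C and A; primed numbers for ring B), and the stereocentre of the target SMILES is read as 2S.

**Ring A fragment**

Step 1
Reactants: 1 phloroglucinol (benzene-1,3,5-triol)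
Product: 2 3,5-bis(methoxymethoxy)phenol
Conditions: NaH (2.0 equiv), MOMCl (2.0 equiv), DMF, 0 °C to rt; chromatography
Reagents that add atoms: chloromethyl methyl ether (MOMCl), COCCl
Why: Williamson-type O-alkylation (MOM acetal protection): the three hydroxyl groups of 1 are equivalent, so two equivalents of base and MOMCl should give the bis-ether as the main component of a mixture that chromatography can separate.

Step 2
Reactants: 2 3,5-bis(methoxymethoxy)phenol
Product: 3 1-(allyloxy)-3,5-bis(methoxymethoxy)benzene
Conditions: allyl bromide, K2CO3, acetone, reflux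
Reagents that add atoms: allyl bromide, C=CCBr
Why: Williamson ether synthesis at the only free phenol, under conditions that leave MOM ethers untouched.

Step 3
Reactants: 3 1-(allyloxy)-3,5-bis(methoxymethoxy)benzene
Product: 4 2-allyl-3,5-bis(methoxymethoxy)phenol
Conditions: N,N-diethylaniline, 190 °C, N2
Reagents that add atoms: none
Why: Aromatic Claisen rearrangement ([3,3]-sigmatropic shift, then tautomerisation): the two ortho carbons are equivalent by symmetry, so only one ortho-allylphenol can form, and the basic solvent protects the MOM ethers.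

Step 4
Reactants: 4 2-allyl-3,5-bis(methoxymethoxy)phenol
Product: 5 2-allyl-6-bromo-3,5-bis(methoxymethoxy)phenol
Conditions: NBS (1.0 equiv), i-Pr2NH (10 mol%), CH2Cl2, −78 °C to 0 °C
Reagents that add atoms: N-bromosuccinimide (NBS), O=C1CCC(=O)N1Br
Why: Amine-catalysed ortho-selective electrophilic bromination of a phenol: the N-bromoamine is held by a hydrogen bond to the OH and should deliver bromine to the one free ortho carbon rather than to the more crowded carbon between the two MOM ethers, and the very electron-rich ring should react much faster than the terminal alkene.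

Step 5
Reactants: 5 2-allyl-6-bromo-3,5-bis(methoxymethoxy)phenol
Product: 8 2-allyl-3,5-bis(methoxymethoxy)-6-(trimethylsilyl)phenyl trifluoromethanesulfonate, via aryl trimethylsilyl ether 6 (not isolated), via lithium silylphenoxide 7 (not isolated)
Conditions: HMDS, THF, 65 °C, then evaporation; n-BuLi, THF, −78 °C; Tf2O, −78 °C to 0 °C
Reagents that add atoms: hexamethyldisilazane (HMDS), C[Si](C)(C)N[Si](C)(C)C; trifluoromethanesulfonic anhydride (Tf2O), O=S(=O)(OS(=O)(=O)C(F)(F)F)C(F)(F)F
Why: Standard sequence to ortho-silylaryl triflates: O-silylation, bromine-lithium exchange (faster at −78 °C than deprotonation of the allylic CH2), retro-Brook 1,3-shift of silicon from O to C, and triflation of the resulting lithium phenoxide.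

**Ring B fragment**

Step 6
Reactants: 9 3,4-dihydroxybenzaldehyde
Product: 10 3-hydroxy-4-(methoxymethoxy)benzaldehyde
Conditions: MOMCl (1.0 equiv), K2CO3 (1.1 equiv), acetone, 0 °C to rt
Reagents that add atoms: chloromethyl methyl ether (MOMCl), COCCl
Why: Regioselective Williamson-type alkylation: the 4-OH, conjugated with the para formyl group, is the more acidic one, so with one equivalent of weak base its phenoxide is the one alkylated.

Step 7
Reactants: 10 3-hydroxy-4-(methoxymethoxy)benzaldehyde
Product: 11 3-(allyloxy)-4-(methoxymethoxy)benzaldehyde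
Conditions: allyl bromide, K2CO3, DMF, rt
Reagents that add atoms: allyl bromide, C=CCBr
Why: Williamson ether synthesis at the remaining phenol.

Step 8
Reactants: 11 3-(allyloxy)-4-(methoxymethoxy)benzaldehyde
Product: 12 2-allyl-3-hydroxy-4-(methoxymethoxy)benzaldehyde
Conditions: N,N-diethylaniline, 180 °C, N2
Reagents that add atoms: none
Why: Aromatic Claisen rearrangement: of the two ortho carbons, C4 is blocked by the OMOM group, so the allyl group should end at C2, between the formyl group and the new phenol.

Step 9
Reactants: 12 2-allyl-3-hydroxy-4-(methoxymethoxy)benzaldehyde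
Product: 13 2-allyl-3-methoxy-4-(methoxymethoxy)benzaldehyde
Conditions: MeI, K2CO3, DMF, rt
Reagents that add atoms: iodomethane, CI
Why: Williamson O-methylation of the only free phenol fixes the 3'-methoxy group of ring B.

Step 10
Reactants: 13 2-allyl-3-methoxy-4-(methoxymethoxy)benzaldehyde
Product: 14 ethyl 3-[2-allyl-3-methoxy-4-(methoxymethoxy)phenyl]-3-oxopropanoate
Conditions: ethyl diazoacetate (1.2 equiv), SnCl2 (10 mol%), CH2Cl2, rt
Reagents that add atoms: ethyl diazoacetate, CCOC(=O)C=[N+]=[N-]
Why: Roskamp reaction: the Lewis-acid-activated aldehyde takes up the diazo ester, and a 1,2-hydride shift with loss of N2 gives the beta-keto ester in one step without base, so the allyl group cannot move into conjugation.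

Step 11
Reactants: 14 ethyl 3-[2-allyl-3-methoxy-4-(methoxymethoxy)phenyl]-3-oxopropanoate
Product: 15 ethyl (3S)-3-[2-allyl-3-methoxy-4-(methoxymethoxy)phenyl]-3-hydroxypropanoate
Conditions: RuCl[(S,S)-TsDPEN](p-cymene) (1 mol%), HCO2H/Et3N (5:2), EtOAc, 30 °C
Reagents that add atoms: none
Why: Noyori asymmetric transfer hydrogenation: the (S,S)-TsDPEN ruthenium hydride orients aryl ketones through the CH/pi contact between its p-cymene ligand and ring B and should give the (S)-carbinol, as with other aryl beta-keto esters, while the outer-sphere hydride transfer leaves the allyl group, the ester and the MOM ether alone.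

Step 12
Reactants: 15 ethyl (3S)-3-[2-allyl-3-methoxy-4-(methoxymethoxy)phenyl]-3-hydroxypropanoate
Product: 16 ethyl (3S)-3-[2-allyl-3-methoxy-4-(methoxymethoxy)phenyl]-3-(trimethylsilyloxy)propanoate
Conditions: TMSCl, imidazole, CH2Cl2, 0 °C; filtration through Et3N-deactivated silica
Reagents that add atoms: chlorotrimethylsilane (TMSCl), C[Si](C)(C)Cl
Why: Routine silylation of a secondary alcohol, which removes the O–H proton and makes the oxygen releasable by fluoride without touching the stereocentre.

**Union and endgame**

Step 13
Reactants: 16 ethyl (3S)-3-[2-allyl-3-methoxy-4-(methoxymethoxy)phenyl]-3-(trimethylsilyloxy)propanoate; 8 2-allyl-3,5-bis(methoxymethoxy)-6-(trimethylsilyl)phenyl trifluoromethanesulfonate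
Product: 19 (2S)-8-allyl-2-[2-allyl-3-methoxy-4-(methoxymethoxy)phenyl]-5,7-bis(methoxymethoxy)chroman-4-one, via caesium alkoxide 17 (not isolated), via aryne 18 (not isolated)
Conditions: 8 (1.3 equiv), CsF (1.5 equiv), 18-crown-6 (0.3 equiv), THF, 0 °C to 23 °C; quench with pH 7 phosphate buffer
Reagents that add atoms: none
Why: Proposed new method: fluoride removes the O–SiMe3 group of 16 to give alkoxide 17 and the C–SiMe3 group of 8 to give aryne 18 by loss of triflate, the oxygen of 17 adds to the aryne carbon that becomes C8a, and the aryl anion formed at C4a attacks the ester carbonyl and expels ethoxide, so that O1–C8a and C4–C4a form in one operation. The closest known reaction types are the fluoride-induced annulation of arynes with salicylate esters to xanthones (O-arylation, then intramolecular acyl capture of the aryl anion) and the insertion of arynes into the N–C(=O) bond of beta-lactams, and the new element is an aliphatic secondary alkoxide with enolisable alpha-hydrogens as the partner. Ring C closes in the 6-exo-trig mode. No stereocentre is created: C2 comes from 15 and should keep its S configuration because the C2–O1 bond is never broken. The needed regioselectivity rests on the C5 OMOM group beside the triple bond, whose inductive pull distorts the aryne so that C8a is the more linear and electrophilic carbon and the charge builds up at C4a next to oxygen, an effect that should outweigh the steric cost of the C8 allyl group and the weak opposing effect of the C7 OMOM group. The silyl ether keeps the flask free of O–H protons that would quench the aryl anion, the ethoxide is taken up as EtOSiMe3 by silyl transfer from further 16 so that little base remains to open ring C by retro-oxa-Michael reaction and racemise C2, and terminal allyl groups are poorer ene partners for the aryne than prenyl groups would be.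

Step 14
Reactants: 19 (2S)-8-allyl-2-[2-allyl-3-methoxy-4-(methoxymethoxy)phenyl]-5,7-bis(methoxymethoxy)chroman-4-one
Product: 20 (2S)-2-[3-methoxy-4-(methoxymethoxy)-2-(3-methylbut-2-enyl)phenyl]-5,7-bis(methoxymethoxy)-8-(3-methylbut-2-enyl)chroman-4-one
Conditions: second-generation Grubbs catalyst (H2IMes)(PCy3)Cl2Ru=CHPh (5 mol%), 1,4-benzoquinone (10 mol%), 2-methylbut-2-ene/CH2Cl2 (1:1), 35 °C, sealed tube
Reagents that add atoms: 2-methylbut-2-ene, CC=C(C)C
Why: Olefin cross-metathesis of both terminal allyl arenes with excess 2-methylbut-2-ene should give both prenyl groups in one operation, because the trisubstituted products do not re-enter the cycle, benzoquinone suppresses double-bond migration, and the neutral medium leaves C2 untouched.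

Step 15
Reactants: 20 (2S)-2-[3-methoxy-4-(methoxymethoxy)-2-(3-methylbut-2-enyl)phenyl]-5,7-bis(methoxymethoxy)-8-(3-methylbut-2-enyl)chroman-4-one
Product: 21 (2S)-5,7-dihydroxy-2-[4-hydroxy-3-methoxy-2-(3-methylbut-2-enyl)phenyl]-8-(3-methylbut-2-enyl)chroman-4-one (CNP0282226.1)
Conditions: HCl (1 M in MeOH), 35 °C, short reaction time; NaHCO3 work-up kept below pH 7
Reagents that add atoms: none
Why: Acid-catalysed acetal exchange (methanolysis of three aryl MOM ethers), the usual deprotection for prenylated flavanones, should spare the methyl ether and the prenyl groups at this temperature and keep the 2S centre, since ring opening by retro-oxa-Michael reaction needs base.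

**Compound list**
1 | phloroglucinol (benzene-1,3,5-triol) | Oc1cc(O)cc(O)c1 | starting material
2 | 3,5-bis(methoxymethoxy)phenol | COCOc1cc(O)cc(OCOC)c1 | intermediate
3 | 1-(allyloxy)-3,5-bis(methoxymethoxy)benzene | C=CCOc1cc(OCOC)cc(OCOC)c1 | intermediate
4 | 2-allyl-3,5-bis(methoxymethoxy)phenol | C=CCc1c(O)cc(OCOC)cc1OCOC | intermediate
5 | 2-allyl-6-bromo-3,5-bis(methoxymethoxy)phenol | C=CCc1c(O)c(Br)c(OCOC)cc1OCOC | intermediate
6 | [2-allyl-6-bromo-3,5-bis(methoxymethoxy)phenoxy]trimethylsilane | C=CCc1c(O[Si](C)(C)C)c(Br)c(OCOC)cc1OCOC | intermediate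
7 | lithium 2-allyl-3,5-bis(methoxymethoxy)-6-(trimethylsilyl)phenoxide | [Li+].[O-]c1c(CC=C)c(OCOC)cc(OCOC)c1[Si](C)(C)C | intermediate
8 | 2-allyl-3,5-bis(methoxymethoxy)-6-(trimethylsilyl)phenyl trifluoromethanesulfonate | C=CCc1c(OCOC)cc(OCOC)c([Si](C)(C)C)c1OS(=O)(=O)C(F)(F)F | intermediate
9 | 3,4-dihydroxybenzaldehyde | O=Cc1ccc(O)c(O)c1 | starting material
10 | 3-hydroxy-4-(methoxymethoxy)benzaldehyde | COCOc1ccc(C=O)cc1O | intermediate
11 | 3-(allyloxy)-4-(methoxymethoxy)benzaldehyde | C=CCOc1cc(C=O)ccc1OCOC | intermediate
12 | 2-allyl-3-hydroxy-4-(methoxymethoxy)benzaldehyde | C=CCc1c(O)c(OCOC)ccc1C=O | intermediate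
13 | 2-allyl-3-methoxy-4-(methoxymethoxy)benzaldehyde | C=CCc1c(OC)c(OCOC)ccc1C=O | intermediate
14 | ethyl 3-[2-allyl-3-methoxy-4-(methoxymethoxy)phenyl]-3-oxopropanoate | CCOC(=O)CC(=O)c1ccc(OCOC)c(OC)c1CC=C | intermediate
15 | ethyl (3S)-3-[2-allyl-3-methoxy-4-(methoxymethoxy)phenyl]-3-hydroxypropanoate | COc1c(OCOC)ccc([C@H](CC(=O)OCC)O)c1CC=C | intermediate
16 | ethyl (3S)-3-[2-allyl-3-methoxy-4-(methoxymethoxy)phenyl]-3-(trimethylsilyloxy)propanoate | COc1c(OCOC)ccc([C@H](CC(=O)OCC)O[Si](C)(C)C)c1CC=C | intermediate
17 | caesium alkoxide of 15, (S) | COc1c(OCOC)ccc([C@H](CC(=O)OCC)[O-])c1CC=C.[Cs+] | intermediate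
18 | 3-allyl-4,6-bis(methoxymethoxy)benzyne (1,2-didehydrobenzene) | C=CCC1=C(OCOC)C=C(OCOC)C#C1 | intermediate
19 | (2S)-8-allyl-2-[2-allyl-3-methoxy-4-(methoxymethoxy)phenyl]-5,7-bis(methoxymethoxy)chroman-4-one | COc1c(OCOC)ccc([C@@H]2CC(=O)c3c(OCOC)cc(OCOC)c(CC=C)c3O2)c1CC=C | intermediate
20 | (2S)-2-[3-methoxy-4-(methoxymethoxy)-2-(3-methylbut-2-enyl)phenyl]-5,7-bis(methoxymethoxy)-8-(3-methylbut-2-enyl)chroman-4-one | COc1c(OCOC)ccc([C@@H]2CC(=O)c3c(OCOC)cc(OCOC)c(CC=C(C)C)c3O2)c1CC=C(C)C | intermediate
21 | (2S)-5,7-dihydroxy-2-[4-hydroxy-3-methoxy-2-(3-methylbut-2-enyl)phenyl]-8-(3-methylbut-2-enyl)chroman-4-one (CNP0282226.1) | COc1c(O)ccc([C@@H]2CC(=O)c3c(O)cc(O)c(CC=C(C)C)c3O2)c1CC=C(C)C | target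

Total step count: 15
Longest linear sequence: 10 steps (steps 6 to 15, from 9)

**Steps most likely to fail**

1. Step 13 (bears the label).
   - What may go wrong: transfer of an alpha-proton of the ester to the aryl anion followed by beta-elimination of the aryloxide; retro-aldol cleavage or base-induced elimination of the silyloxy ester before the alkoxide meets the aryne; addition of the bulky alkoxide at the wrong end of the triple bond.
   - Fallback (known chemistry, the two bonds made one after the other): it sets out from 14 and 5 and comes back to the route at 19. Asymmetric transfer hydrogenation of 14 with RuCl[(R,R)-TsDPEN](p-cymene) gives the (3R)-hydroxy ester F1. Aminolysis with MeNH(OMe)·HCl and i-PrMgCl gives the (3R)-hydroxy Weinreb amide F2. Mitsunobu etherification with bromophenol 5 (PPh3, DIAD, toluene, high concentration) inverts the carbinol carbon and gives the (3S)-aryl ether Weinreb amide F3. Bromine-lithium exchange with n-BuLi at −78 °C then closes ring C by Parham cyclisation onto the amide and gives 19.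

2. Step 4.
   - What may go wrong: bromination at the carbon between the two MOM ethers, double bromination, or attack of the bromine source on the allyl double bond.
   - Fallback (regiochemistry fixed by symmetry and by a blocked position rather than by directing effects): it sets out from 1 and comes back at 5. Monobromination of 1 with NBS (1 equiv, low temperature), where all three ring CH positions are equivalent, gives 2-bromobenzene-1,3,5-triol F4. Double MOM protection with separation of the isomeric bis-ethers gives 2-bromo-3,5-bis(methoxymethoxy)phenol F5. Allylation (allyl bromide, K2CO3) gives 1-(allyloxy)-2-bromo-3,5-bis(methoxymethoxy)benzene F6. Its aromatic Claisen rearrangement can end only at the one free ortho carbon and gives 5.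

3. Step 10.
   - What may go wrong: migration of the electron-rich aryl group in place of hydride after addition of the diazo ester, slow reaction of the hindered aldehyde, or loss of the MOM ether to the Lewis acid.
   - Fallback (carbon-carbon bond made by an enolate, oxidation level adjusted afterwards): it sets out from 13 and comes back at 14. Aldol addition of the lithium enolate of ethyl acetate (LDA, THF, −78 °C) gives the racemic hydroxy ester F7. Oxidation with Dess–Martin periodinane in CH2Cl2 gives 14.

**Further compounds**
F1 | step 13 | ethyl (3R)-3-[2-allyl-3-methoxy-4-(methoxymethoxy)phenyl]-3-hydroxypropanoate | COc1c(OCOC)ccc([C@@H](CC(=O)OCC)O)c1CC=C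
F2 | step 13 | (3R)-3-[2-allyl-3-methoxy-4-(methoxymethoxy)phenyl]-3-hydroxy-N-methoxy-N-methylpropanamide | COc1c(OCOC)ccc([C@@H](CC(=O)N(C)OC)O)c1CC=C
F3 | step 13 | (3S)-3-[2-allyl-6-bromo-3,5-bis(methoxymethoxy)phenoxy]-3-[2-allyl-3-methoxy-4-(methoxymethoxy)phenyl]-N-methoxy-N-methylpropanamide | COc1c(OCOC)ccc([C@H](CC(=O)N(C)OC)Oc2c(Br)c(OCOC)cc(OCOC)c2CC=C)c1CC=C
F4 | step 4 | 2-bromobenzene-1,3,5-triol | Oc1cc(O)c(Br)c(O)c1
F5 | step 4 | 2-bromo-3,5-bis(methoxymethoxy)phenol | COCOc1cc(O)c(Br)c(OCOC)c1
F6 | step 4 | 1-(allyloxy)-2-bromo-3,5-bis(methoxymethoxy)benzene | C=CCOc1cc(OCOC)cc(OCOC)c1Br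
F7 | step 10 | ethyl 3-[2-allyl-3-methoxy-4-(methoxymethoxy)phenyl]-3-hydroxypropanoate (racemic) | COc1c(OCOC)ccc(C(O)CC(=O)OCC)c1CC=C
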